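## Structural features

Manuifolin D (25) is a (3R)-isoflavan: a chroman (benzo ring A fused to pyran ring C) that carries aryl ring B on C3. C3 is the only stereocentre; it is a tertiary C–H flanked by two methylene groups (C2 on O1, C4 on C4a), so no neighbouring stereocentre or carbonyl group can relay its configuration. Ring A bears a free 7-OH. Ring B is a 1,2,4,5-tetrasubstituted benzene with a free 2′-OH, a 4′-O-prenyl ether and a 5′-(1,1-dimethylallyl) group whose quaternary benzylic carbon sits next to the ether oxygen.

The fragile elements are the aryl prenyl ether (acid, Lewis acid, heat above about 150 °C), the two alkenes (no hydrogenation, ozonolysis or strong electrophiles) and the electron-rich phenols. Acidic deprotection and hydrogenolysis are therefore excluded, and only fluoride- or mild base-labile protecting groups can be used.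

The real difficulty is twofold: creating the isolated C3 stereocentre catalytically, and telling four aryl oxygens apart (O1, O7, O2′, O4′). The key step exploits the C3–C4 ethylene unit: C4 is bonded to C4a of ring A, C3 to C1′ of ring B, and the one-carbon branch C2 can be delivered later through a C3–boron bond. A vinyl group placed between the two arenes therefore assembles the whole C1′–C3–C4–C4a array and fixes C3 in one operation.

## Logic of the disconnections

25 ⇒ 24. The last bond cut is O2′–Si. A silyl ether is the only mask on O2′ that can be removed without acid or hydrogen, so fluoride is reserved for the final step. The forward step must leave the prenyl ether and both alkenes untouched, which buffered fluoride does.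

24 ⇒ 23. Ring C is opened at O1–C2. This bond can be made by SN2 attack of the O8a phenol on an activated primary carbon, which does not involve C3. The gain is an acyclic 1,3-diaryl-propanol. The demand is that O8a be free while O2′ stays masked, because a free O2′ would close a five-membered ring onto the same carbon. O7 cannot reach C2 and only has to be kept from reacting intermolecularly by dilution.

23 ⇒ 22. Two O–Si bonds on ring A are cut. Both ring A oxygens carry tert-butyldimethylsilyl groups, and O2′ carries a triisopropylsilyl group flanked by the branched C3 substituent. The groups to be removed are thus the intrinsically more labile ones, and the one to be kept is the most robust and most hindered. The opposite pattern (triisopropylsilyl on O7, tert-butyldimethylsilyl on O8a) would ask for cleavage of a hindered labile group beside an unhindered robust one and would cost one more step on the way to ring A; it was rejected.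

22 ⇒ 20 (through 21). The C3–C2 bond is cut and replaced by C3–B. A 1,2-boronate shift onto a chloromethyl carbenoid inserts C2 with retention at C3, and oxidation of the new primary C–B bond supplies the hydroxyl. The gain is that C2 and its oxygen come from C1 and O1 reagents. The demand is a configurationally defined secondary benzylic boronic ester and capture of the carbenoid before it decomposes.

20 ⇒ 12 + 18 + 17 (through 19). C3–C1′ and C4–C4a are cut together. The three pieces are of comparable complexity, the route becomes convergent, and the only stereocentre is made under catalyst control. The forward step needs complete formation of the four-coordinate borate from hindered 12, a metallate shift that is faster than direct transmetalation or Heck arylation of the spectator alkenes, and facial control by the ligand despite an ortho silyloxy group on each arene.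

17 ⇒ 16 ⇒ 14 ⇒ 13 (through 15). The S–O bond, then the aryl C–O bond (traced back to the formyl carbon), then two O–Si bonds are cut. In 13 the carbon that must become C4a already has oxygen ortho and para to it, so no regiochemical decision is needed. The demand is that the silyl group on the ortho oxygen does not move to the newly freed neighbouring oxygen before sulfonylation.

12 ⇒ 11. The C1′–B bond is traced to C1′–Br; the forward step must not touch the prenyl ether or the alkenes, which a weak-base palladium borylation below 100 °C allows.

11 ⇒ 9 + 10. The O4′–CH2 bond of the prenyl ether is cut. Putting this alkylation late keeps the acid- and heat-sensitive ether out of the earlier steps. It requires a free O4′ beside a protected O2′.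

9 ⇒ 7 ⇒ 6 ⇒ 5 ⇒ 4 (through 8). The terminal C=C is traced to a lactol carbon, the lactol to a lactone, the two methyl groups to a double enolate alkylation, and the O2′–Si bond to a free phenol. The lactone oxygen is O4′ and the lactone α-carbon is the future quaternary carbon. The methylenation that creates the vinyl group therefore releases exactly the phenol that is to be prenylated, and the two ring B oxygens are distinguished by connectivity and not by selectivity.

4 ⇒ 2 ⇒ 1 (through 3). The lactone C–O bond, both O–CH3 bonds and the C–Br bond are cut. Demethylation is placed before any alkene exists, which removes the danger of acid-induced cyclisation of a dimethylallyl phenol. Bromination on the dimethyl ether has one strongly preferred site (para to one methoxy, ortho to the other).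

## Other disconnections considered

Alternative 1: Ring B is built last by a Danheiser benzannulation. The cuts are C1′–C6′, C1′–C2′, C3′–C4′ and C4′–C5′. Irradiation of the diazo enone A1 (already carrying the (3R)-chroman) would trigger a Wolff rearrangement, and the resulting ketene would add the siloxyalkyne A2. Four-electron ring opening, six-electron closure and tautomerisation would then give the phenol A3, after which O-alkylation with 10 and desilylation would finish the synthesis.
- In its favour: the substitution pattern of ring B follows from connectivity alone, and A3 emerges with O4′ free and O2′ silylated. On this point it is better than the chosen plan, which spends eight steps on ring B. Only two steps follow the key step, against four in the chosen plan.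
- Against it here: the carbene from A1 sits next to the C3–H, so a 1,2-hydride shift competes with the Wolff shift and would destroy the stereocentre. The 3,3-dimethyl-1,4-diene unit of A1 is a classical di-π-methane substrate under irradiation. The stereocentre has to be made earlier by a separate asymmetric step and carried through diazo transfer and photolysis.
- Comparison: structurally it is more linear (ring B grows on the chroman), whereas the chosen plan is convergent. Mechanistically it relies on a pericyclic cascade that must spare a stereocentre, while the chosen plan creates the stereocentre in the key step. The total step count is expected to be similar or higher once the enantioenriched chroman ketone and A1 are counted.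

Alternative 2: Ring A is folded from a masked triketide chain by cutting C4a–C5. Methanolic KOH would unmask the β-methoxy enone of A4 as an aldehyde, the enolate at C4a would add to it, and dehydration and enolisation would give the 4-alkylresorcinol A5.
- In its favour: the oxygen pattern of ring A comes directly from the carbonyl positions, so no Dakin-type oxidation and no silyl migration risk arise. On this point it is better than the chosen plan. The conditions are basic and spare the prenyl ether.
- Against it here: 1,3,5-tricarbonyl chains readily close through oxygen to pyranones and undergo retro-Claisen cleavage. A4 must be assembled on a chiral fragment that already contains all of ring B, which makes the route linear and long. The 2-(trimethylsilyl)ethoxymethyl ether on O2′ needs forcing fluoride or acid at the end, which suits the prenyl ether worse than a silyl ether does.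
- Comparison: the endgame from A5 (desilylation of the primary alcohol, Mitsunobu closure through O8a in the presence of a free O7) is the equal of the chosen endgame. The stereocentre is set by a separate earlier step, not by the key step, and the step count is expected to be clearly higher.

Alternative 3: Ring C is closed by annulation of an acyl-ammonium-derived enolate onto a quinone methide; the cuts are C3–C4 and O1–C2 (acyl). A chiral isothiourea would activate the pentafluorophenyl ester A6. Carbonate base would release the ortho-quinone methide A8 from the sulfone A7. Michael addition and lactonisation would give the dihydrocoumarin A9, which would be reduced to the phenol-alcohol, closed by Mitsunobu reaction and desilylated.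
- In its favour: one metal-free step forms ring C and the stereocentre. O8a arrives acylated and is the only free phenol after reduction, so no discrimination between silyl ethers is needed; on this point it is better than the chosen plan. Three steps follow the key step, against four.
- Against it here: the new stereocentre in A9 is benzylic and α to an aryl ester, and can epimerise under the carbonate base and again at the aldehyde stage of the reduction. A8 has no substituent at the methide carbon, so all induction must come from the enolate face, and such unsubstituted methides oligomerise easily. A6 needs an extra two-carbon chain on ring B beyond 11.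
- Comparison: the step count is comparable, the protecting-group logic is simpler, and the configurational security is lower than for a C–B stereocentre, which is stable and is transferred with retention.

Key step: step 12

Remark on the chemistry: the sense of induction of the ferrocenyl bisphosphine is not assigned here; both antipodes are available, and the one that leads to (R)-20 is meant throughout.

Step 1
Reactants: 1 2,4-dimethoxyphenylacetic acid
Product: 2 2-(5-bromo-2,4-dimethoxyphenyl)acetic acid
Conditions: NBS (1.05 equiv), MeCN, 0 °C → rt
Reagents that add atoms: N-bromosuccinimide, O=C1CCC(=O)N1Br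
Why: Electrophilic aromatic bromination; C5 is para to the 2-methoxy and ortho to the 4-methoxy group, whereas C3 lies between two methoxy groups and C6 is meta to both, so one bromide is expected.

Step 2
Reactants: 2 2-(5-bromo-2,4-dimethoxyphenyl)acetic acid
Product: 4 5-bromo-6-hydroxybenzofuran-2(3H)-one, via dihydroxy acid 3 (not isolated)
Conditions: BBr3 (3.5 equiv), CH2Cl2, −78 °C → rt; H2O; then TsOH·H2O (cat.), toluene, reflux
Reagents that add atoms: none
Why: Lewis acid cleavage of both aryl methyl ethers followed by acid-catalysed lactonisation; only the hydroxyl ortho to the acetic acid chain can form the five-membered lactone, which distinguishes the two phenolic oxygens before any alkene is present.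

Step 3
Reactants: 4 5-bromo-6-hydroxybenzofuran-2(3H)-one
Product: 5 5-bromo-6-(triisopropylsilyloxy)benzofuran-2(3H)-one
Conditions: TIPSCl, imidazole, DMF, rt
Reagents that add atoms: triisopropylsilyl chloride, CC(C)[Si](Cl)(C(C)C)C(C)C
Why: Standard silylation of the single free phenol (the future O2′); imidazole is too weak a base to alkylate or open the lactone irreversibly.

Step 4
Reactants: 5 5-bromo-6-(triisopropylsilyloxy)benzofuran-2(3H)-one
Product: 6 5-bromo-3,3-dimethyl-6-(triisopropylsilyloxy)benzofuran-2(3H)-one
Conditions: NaH (2.4 equiv), MeI (3 equiv), THF, 0 °C → rt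
Reagents that add atoms: iodomethane, CI
Why: Double C-alkylation of a benzofuranone enolate with a soft electrophile, a known route to 3,3-dialkylbenzofuranones; the non-nucleophilic base leaves the aryl silyl ether and the aryl bromide alone.

Step 5
Reactants: 6 5-bromo-3,3-dimethyl-6-(triisopropylsilyloxy)benzofuran-2(3H)-one
Product: 7 5-bromo-3,3-dimethyl-6-(triisopropylsilyloxy)-2,3-dihydrobenzofuran-2-ol (racemic at the hemiacetal carbon, which is lost in step 6)
Conditions: i-Bu2AlH (1.1 equiv), CH2Cl2, −78 °C; then aq. potassium sodium tartrate
Reagents that add atoms: none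
Why: Partial reduction of a lactone to the lactol; the tetrahedral aluminium alkoxide persists at low temperature and the gem-dimethyl group favours the closed hemiacetal.

Step 6
Reactants: 7 5-bromo-3,3-dimethyl-6-(triisopropylsilyloxy)-2,3-dihydrobenzofuran-2-ol
Product: 9 4-bromo-2-(2-methylbut-3-en-2-yl)-5-(triisopropylsilyloxy)phenol, via ring-opened hydroxy aldehyde 8 (not isolated)
Conditions: Ph3PCH3Br (3.2 equiv), NaN(SiMe3)2 (3.0 equiv), THF, 0 °C → 50 °C
Reagents that add atoms: methyltriphenylphosphonium bromide, C[P+](c1ccccc1)(c1ccccc1)c1ccccc1.[Br-]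
Why: Wittig methylenation of a lactol through its open aldehyde form, which has no α-hydrogen; the step creates the 1,1-dimethylallyl group and releases the ortho phenol (O4′) while O2′ stays silylated.

Step 7
Reactants: 9 4-bromo-2-(2-methylbut-3-en-2-yl)-5-(triisopropylsilyloxy)phenol; 10 prenyl bromide
Product: 11 [2-bromo-4-(2-methylbut-3-en-2-yl)-5-(3-methylbut-2-enyloxy)phenoxy]triisopropylsilane (ring B bromide)
Conditions: NaH, n-Bu4NI (cat.), THF/DMF, 0 °C → rt
Reagents that add atoms: none
Why: Williamson etherification; the sodium phenoxide in a dipolar aprotic medium reacts at oxygen and at the primary carbon of the allylic bromide, and no nucleophilic base is present that could attack the silyl ether.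

Step 8
Reactants: 11 ring B bromide
Product: 12 triisopropyl[4-(2-methylbut-3-en-2-yl)-5-(3-methylbut-2-enyloxy)-2-(4,4,5,5-tetramethyl-1,3,2-dioxaborolan-2-yl)phenoxy]silane (ring B pinacol boronate)
Conditions: B2pin2 (1.3 equiv), PdCl2(dppf) (5 mol %), KOAc, 1,4-dioxane, 90 °C
Reagents that add atoms: bis(pinacolato)diboron, CC1(C)OB(B2OC(C)(C)C(C)(C)O2)OC1(C)C
Why: Miyaura borylation of an aryl bromide; acetate is too weak a base to promote a following Suzuki coupling, and the temperature is well below that of a Claisen rearrangement of the prenyl ether.

Step 9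
Reactants: 13 2,4-dihydroxybenzaldehyde
Product: 14 2,4-bis(tert-butyldimethylsilyloxy)benzaldehyde
Conditions: TBSCl (2.4 equiv), imidazole, DMF, rt
Reagents that add atoms: tert-butyldimethylsilyl chloride, CC(C)(C)[Si](C)(C)Cl
Why: Exhaustive silylation of both phenols in one operation; no regiochemical choice is involved.

Step 10
Reactants: 14 2,4-bis(tert-butyldimethylsilyloxy)benzaldehyde
Product: 16 2,4-bis(tert-butyldimethylsilyloxy)phenol, via aryl formate 15 (not isolated)
Conditions: mCPBA, CH2Cl2, 0 °C → rt; then KHCO3, MeOH, 0 °C, short contact
Reagents that add atoms: 3-chloroperoxybenzoic acid, O=C(OO)c1cccc(Cl)c1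
Why: Baeyer–Villiger (Dakin-type) oxidation; in an ortho,para-dioxygenated benzaldehyde the electron-rich aryl group migrates to oxygen, and the aryl formate is methanolysed far faster than an aryl silyl ether. Weak base, low temperature and immediate use are chosen to suppress a shift of the 2-O silyl group onto the new neighbouring phenol.

Step 11
Reactants: 16 2,4-bis(tert-butyldimethylsilyloxy)phenol
Product: 17 2,4-bis(tert-butyldimethylsilyloxy)phenyl trifluoromethanesulfonate (ring A triflate)
Conditions: Tf2O, pyridine, CH2Cl2, −78 → 0 °C
Reagents that add atoms: trifluoromethanesulfonic anhydride, O=S(=O)(OS(=O)(=O)C(F)(F)F)C(F)(F)F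
Why: O-Sulfonylation of a phenol; pyridine does not generate enough phenoxide for silyl migration, and triflation at low temperature is fast.

Step 12
Reactants: 12 ring B pinacol boronate; 18 vinylmagnesium bromide; 17 ring A triflate
Product: 20 (R)-2-{2-[2,4-bis(tert-butyldimethylsilyloxy)phenyl]-1-[5-(2-methylbut-3-en-2-yl)-4-(3-methylbut-2-enyloxy)-2-(triisopropylsilyloxy)phenyl]ethyl}-4,4,5,5-tetramethyl-1,3,2-dioxaborolane, via magnesium vinylborate 19 (not isolated)
Conditions: 18 (1.0 equiv), THF, 0 °C → rt; then NaOTf, 17, Pd(OAc)2 (2 mol %), MandyPhos-type ligand (1,1′-bis(diphenylphosphino)-2,2′-bis[α-(dimethylamino)benzyl]ferrocene, one enantiomer, 2.4 mol %), THF, 40–60 °C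
Reagents that add atoms: none
Why: Addition of 18 to the boron of 12 gives the four-coordinate vinylborate 19; Pd(OAc)2 is reduced in the flask to zerovalent palladium, which inserts into the C–O bond of 17 to give a cationic arylpalladium (divalent palladium) triflate held by the bidentate ligand. This electrophilic complex binds the vinyl group of 19 and induces a 1,2-shift of ring B from boron to the adjacent carbon (C3–C1′), anti to palladium, while palladium bonds to the terminal carbon; reductive elimination then forms C4–C4a and returns zerovalent palladium. The closest known reaction type is the Pd(OAc)2/MandyPhos-catalysed enantioselective conjunctive cross-coupling of aryl(vinyl)borates with aryl triflates. No ring is closed. The single new stereocentre (C3) is set under catalyst control: the ligand decides which face of the bound vinyl group receives the migrating aryl group. The step needs the metallate shift to outrun direct transfer of aryl or vinyl from boron to palladium, β-hydride elimination and Heck arylation of the other alkenes. The chelating ligand leaves no free site for transmetalation or β-hydride elimination, the triflate (with NaOTf removing bromide) keeps palladium cationic, and the anionic vinylborate is a far better π-donor than the neopentyl-type vinyl group or the trisubstituted prenyl alkene. The basic, non-oxidising medium leaves the aryl silyl ethers and the prenyl ether untouched.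

Step 13
Reactants: 20 (R)-secondary benzylic pinacol boronate
Product: 22 (2R)-3-[2,4-bis(tert-butyldimethylsilyloxy)phenyl]-2-[5-(2-methylbut-3-en-2-yl)-4-(3-methylbut-2-enyloxy)-2-(triisopropylsilyloxy)phenyl]propan-1-ol, via homologated primary boronate 21 (not isolated)
Conditions: BrCH2Cl (3 equiv), n-BuLi (2.5 equiv), THF, −78 °C → rt; then NaBO3·4H2O, THF/H2O, rt
Reagents that add atoms: bromochloromethane, ClCBr; sodium perborate tetrahydrate, O.O.O.O.[Na+].[O-]OB=O
Why: Matteson homologation: chloromethyllithium made in the presence of 20 is trapped at boron, and the 1,2-shift of C3 with loss of chloride occurs with retention on warming, after excess carbenoid has decomposed, which limits a second insertion. Perborate then oxidises the primary C–B bond under mild conditions that do not touch the alkenes.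

Step 14
Reactants: 22 (2R)-configured primary alcohol
Product: 23 4-{(2R)-3-hydroxy-2-[5-(2-methylbut-3-en-2-yl)-4-(3-methylbut-2-enyloxy)-2-(triisopropylsilyloxy)phenyl]propyl}benzene-1,3-diol
Conditions: K2CO3, MeOH/THF, 0 °C → rt, monitored
Reagents that add atoms: none
Why: Base-mediated methanolysis of aryl silyl ethers; the two tert-butyldimethylsilyl groups on ring A are cleaved much faster than the triisopropylsilyl group, which is intrinsically more robust and is shielded by the adjacent branched carbon.

Step 15
Reactants: 23 triol
Product: 24 (3R)-3-[5-(2-methylbut-3-en-2-yl)-4-(3-methylbut-2-enyloxy)-2-(triisopropylsilyloxy)phenyl]chroman-7-ol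
Conditions: PPh3, DIAD, THF (0.01 M), 0 °C → rt
Reagents that add atoms: none
Why: Intramolecular Mitsunobu etherification (6-exo-tet) of the O8a phenol onto the activated primary carbon C2; C3 is not involved, O2′ is masked so no five-membered ring can form, and O7 cannot reach C2, so dilution suffices to suppress intermolecular reaction.

Step 16
Reactants: 24 (3R)-2′-O-silyl isoflavan
Product: 25 Manuifolin D, (3R)-3-[2-hydroxy-5-(2-methylbut-3-en-2-yl)-4-(3-methylbut-2-enyloxy)phenyl]chroman-7-ol
Conditions: TBAF, AcOH, THF, 0 °C → rt
Reagents that add atoms: none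
Why: Fluoride cleavage of the aryl triisopropylsilyl ether; the acetic acid buffer keeps the electron-rich phenoxides protonated, and neither the prenyl ether nor the alkenes react with fluoride.

Compound list

1 | 2,4-dimethoxyphenylacetic acid | COc1ccc(CC(=O)O)c(OC)c1 | starting material
2 | 2-(5-bromo-2,4-dimethoxyphenyl)acetic acid | COc1cc(OC)c(CC(=O)O)cc1Br | intermediate
3 | 2-(5-bromo-2,4-dihydroxyphenyl)acetic acid (formed in the flask) | O=C(O)Cc1cc(Br)c(O)cc1O | intermediate
4 | 5-bromo-6-hydroxybenzofuran-2(3H)-one | O=C1Cc2cc(Br)c(O)cc2O1 | intermediate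
5 | 5-bromo-6-(triisopropylsilyloxy)benzofuran-2(3H)-one | O=C1Cc2cc(Br)c(O[Si](C(C)C)(C(C)C)C(C)C)cc2O1 | intermediate
6 | 5-bromo-3,3-dimethyl-6-(triisopropylsilyloxy)benzofuran-2(3H)-one | CC1(C)C(=O)Oc2cc(O[Si](C(C)C)(C(C)C)C(C)C)c(Br)cc21 | intermediate
7 | 5-bromo-3,3-dimethyl-6-(triisopropylsilyloxy)-2,3-dihydrobenzofuran-2-ol (racemic hemiacetal) | CC1(C)C(O)Oc2cc(O[Si](C(C)C)(C(C)C)C(C)C)c(Br)cc21 | intermediate
8 | 2-[5-bromo-2-hydroxy-4-(triisopropylsilyloxy)phenyl]-2-methylpropanal (formed in the flask) | CC(C)(C=O)c1cc(Br)c(O[Si](C(C)C)(C(C)C)C(C)C)cc1O | intermediate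
9 | 4-bromo-2-(2-methylbut-3-en-2-yl)-5-(triisopropylsilyloxy)phenol | C=CC(C)(C)c1cc(Br)c(O[Si](C(C)C)(C(C)C)C(C)C)cc1O | intermediate
10 | prenyl bromide (1-bromo-3-methylbut-2-ene) | CC(C)=CCBr | starting material
11 | [2-bromo-4-(2-methylbut-3-en-2-yl)-5-(3-methylbut-2-enyloxy)phenoxy]triisopropylsilane | C=CC(C)(C)c1cc(Br)c(O[Si](C(C)C)(C(C)C)C(C)C)cc1OCC=C(C)C | intermediate
12 | triisopropyl[4-(2-methylbut-3-en-2-yl)-5-(3-methylbut-2-enyloxy)-2-(4,4,5,5-tetramethyl-1,3,2-dioxaborolan-2-yl)phenoxy]silane | C=CC(C)(C)c1cc(B2OC(C)(C)C(C)(C)O2)c(O[Si](C(C)C)(C(C)C)C(C)C)cc1OCC=C(C)C | intermediate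
13 | 2,4-dihydroxybenzaldehyde | O=Cc1ccc(O)cc1O | starting material
14 | 2,4-bis(tert-butyldimethylsilyloxy)benzaldehyde | O=Cc1ccc(O[Si](C)(C)C(C)(C)C)cc1O[Si](C)(C)C(C)(C)C | intermediate
15 | 2,4-bis(tert-butyldimethylsilyloxy)phenyl formate (formed in the flask) | O=COc1ccc(O[Si](C)(C)C(C)(C)C)cc1O[Si](C)(C)C(C)(C)C | intermediate
16 | 2,4-bis(tert-butyldimethylsilyloxy)phenol | Oc1ccc(O[Si](C)(C)C(C)(C)C)cc1O[Si](C)(C)C(C)(C)C | intermediate
17 | 2,4-bis(tert-butyldimethylsilyloxy)phenyl trifluoromethanesulfonate | O=S(=O)(Oc1ccc(O[Si](C)(C)C(C)(C)C)cc1O[Si](C)(C)C(C)(C)C)C(F)(F)F | intermediate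
18 | vinylmagnesium bromide | C=C[Mg]Br | starting material
19 | bromomagnesium aryl(vinyl)(pinacolato)borate from 12 (formed in the flask) | C=C[B-]1(c2cc(C(C)(C)C=C)c(OCC=C(C)C)cc2O[Si](C(C)C)(C(C)C)C(C)C)OC(C)(C)C(C)(C)O1.[Mg+]Br | intermediate
20 | (R)-2-{2-[2,4-bis(tert-butyldimethylsilyloxy)phenyl]-1-[5-(2-methylbut-3-en-2-yl)-4-(3-methylbut-2-enyloxy)-2-(triisopropylsilyloxy)phenyl]ethyl}-4,4,5,5-tetramethyl-1,3,2-dioxaborolane | C=CC(C)(C)c1cc([C@@H](Cc2ccc(O[Si](C)(C)C(C)(C)C)cc2O[Si](C)(C)C(C)(C)C)B2OC(C)(C)C(C)(C)O2)c(O[Si](C(C)C)(C(C)C)C(C)C)cc1OCC=C(C)C | intermediate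
21 | (R)-2-{3-[2,4-bis(tert-butyldimethylsilyloxy)phenyl]-2-[5-(2-methylbut-3-en-2-yl)-4-(3-methylbut-2-enyloxy)-2-(triisopropylsilyloxy)phenyl]propyl}-4,4,5,5-tetramethyl-1,3,2-dioxaborolane (formed in the flask) | C=CC(C)(C)c1cc([C@@H](Cc2ccc(O[Si](C)(C)C(C)(C)C)cc2O[Si](C)(C)C(C)(C)C)CB2OC(C)(C)C(C)(C)O2)c(O[Si](C(C)C)(C(C)C)C(C)C)cc1OCC=C(C)C | intermediate
22 | (2R)-3-[2,4-bis(tert-butyldimethylsilyloxy)phenyl]-2-[5-(2-methylbut-3-en-2-yl)-4-(3-methylbut-2-enyloxy)-2-(triisopropylsilyloxy)phenyl]propan-1-ol | C=CC(C)(C)c1cc([C@@H](Cc2ccc(O[Si](C)(C)C(C)(C)C)cc2O[Si](C)(C)C(C)(C)C)CO)c(O[Si](C(C)C)(C(C)C)C(C)C)cc1OCC=C(C)C | intermediate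
23 | 4-{(2R)-3-hydroxy-2-[5-(2-methylbut-3-en-2-yl)-4-(3-methylbut-2-enyloxy)-2-(triisopropylsilyloxy)phenyl]propyl}benzene-1,3-diol | C=CC(C)(C)c1cc([C@@H](Cc2ccc(O)cc2O)CO)c(O[Si](C(C)C)(C(C)C)C(C)C)cc1OCC=C(C)C | intermediate
24 | (3R)-3-[5-(2-methylbut-3-en-2-yl)-4-(3-methylbut-2-enyloxy)-2-(triisopropylsilyloxy)phenyl]chroman-7-ol | C=CC(C)(C)c1cc([C@@H]2COc3cc(O)ccc3C2)c(O[Si](C(C)C)(C(C)C)C(C)C)cc1OCC=C(C)C | intermediate
25 | Manuifolin D, (3R)-3-[2-hydroxy-5-(2-methylbut-3-en-2-yl)-4-(3-methylbut-2-enyloxy)phenyl]chroman-7-ol | C=CC(C)(C)c1cc([C@@H]2COc3cc(O)ccc3C2)c(O)cc1OCC=C(C)C | target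

Total step count: 16. Longest linear sequence: 13 steps (steps 1 to 8, step 12, steps 13 to 16); the ring A branch (steps 9 to 11) joins at step 12.

Least certain steps

Step 12 (key step).
- What may go wrong: the Grignard reagent may add incompletely to the crowded boron of 12, which carries an ortho triisopropylsilyloxy group. Free 18 and three-coordinate 12 would then feed direct cross-coupling. Slow alkene binding by the ortho-silyloxy arylpalladium would in turn give time for Heck arylation of the dimethylallyl vinyl group and erode facial selectivity.
- Fallback: it sets out from 11 and assembles the same borate from the other side. Bromine–lithium exchange (n-BuLi, THF, −78 °C, kept cold so that the silyl group does not shift from oxygen to carbon) would give the aryllithium F1. F1 would be trapped by the unhindered vinylboronic acid pinacol ester to give the lithium aryl(vinyl)(pinacolato)borate F2, free of magnesium halide. F2 would then be coupled with 17 under the same Pd(OAc)2/ferrocenyl bisphosphine catalyst, the organolithium form of the conjunctive coupling. It comes back to the route at 20 and makes step 8 unnecessary.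

Step 10.
- What may go wrong: once the phenol is free, the silyl group on the neighbouring oxygen can shift to it under base, scrambling which oxygen is later sulfonylated. The aryl silyl ethers may also be partly cleaved during removal of the formate.
- Fallback: it sets out from 12 (with 18) and abandons the phenol and the triflate. Commercial 4-bromoresorcinol F3, whose substitution pattern is fixed, would be bis-silylated (TBSCl, imidazole, DMF) to 1-bromo-2,4-bis(tert-butyldimethylsilyloxy)benzene F4. F4 would be used as the electrophile with borate 19 under the same palladium catalyst, with NaOTf as halide scavenger, the known organohalide variant of this coupling. It comes back at 20 and replaces steps 9 to 11 by one step.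

Step 5.
- What may go wrong: over-reduction, because the aluminium hemiacetal of an aryl lactone can collapse with loss of the aryloxide and be reduced again; or incomplete reduction of the hindered carbonyl.
- Fallback: it sets out from 6. Full reduction with LiAlH4 (THF, 0 °C) would give 2-[5-bromo-2-hydroxy-4-(triisopropylsilyloxy)phenyl]-2-methylpropan-1-ol F5. Phenol-selective alkylation with 10 (K2CO3, acetone) would give 2-[5-bromo-2-(3-methylbut-2-enyloxy)-4-(triisopropylsilyloxy)phenyl]-2-methylpropan-1-ol F6. Dess–Martin oxidation would give the aldehyde 2-[5-bromo-2-(3-methylbut-2-enyloxy)-4-(triisopropylsilyloxy)phenyl]-2-methylpropanal F7, and Wittig methylenation (Ph3PCH3Br, NaN(SiMe3)2) would give 11, where it comes back to the route, one step longer.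

Step 15.
- What may go wrong: closure at the β-branched primary carbon may be slow, so that intermolecular etherification through the free O7 phenol or alkylation of the reduced azodicarboxylate competes.
- Fallback: it sets out from 22 and replaces the Mitsunobu activation by a sulfonate displacement. Mesylation (MsCl, Et3N, CH2Cl2, 0 °C), done while all phenols are still silylated, would give (2R)-3-[2,4-bis(tert-butyldimethylsilyloxy)phenyl]-2-[5-(2-methylbut-3-en-2-yl)-4-(3-methylbut-2-enyloxy)-2-(triisopropylsilyloxy)phenyl]propyl methanesulfonate F8. Treatment with K2CO3 in MeOH/THF at high dilution would unmask the ring A phenoxides, and the O8a phenoxide would close ring C by intramolecular SN2 displacement as soon as it is formed. It comes back at 24.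

Further compounds

F1 | step 12 | [4-(2-methylbut-3-en-2-yl)-5-(3-methylbut-2-enyloxy)-2-(triisopropylsilyloxy)phenyl]lithium | [Li]c1cc(C(C)(C)C=C)c(OCC=C(C)C)cc1O[Si](C(C)C)(C(C)C)C(C)C
F2 | step 12 | lithium aryl(vinyl)(pinacolato)borate from F1 | C=C[B-]1(c2cc(C(C)(C)C=C)c(OCC=C(C)C)cc2O[Si](C(C)C)(C(C)C)C(C)C)OC(C)(C)C(C)(C)O1.[Li+]
F3 | step 10 | 4-bromoresorcinol | Oc1ccc(Br)c(O)c1
F4 | step 10 | 1-bromo-2,4-bis(tert-butyldimethylsilyloxy)benzene | CC(C)(C)[Si](C)(C)Oc1ccc(Br)c(O[Si](C)(C)C(C)(C)C)c1
F5 | step 5 | 2-[5-bromo-2-hydroxy-4-(triisopropylsilyloxy)phenyl]-2-methylpropan-1-ol | CC(C)(CO)c1cc(Br)c(O[Si](C(C)C)(C(C)C)C(C)C)cc1O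
F6 | step 5 | 2-[5-bromo-2-(3-methylbut-2-enyloxy)-4-(triisopropylsilyloxy)phenyl]-2-methylpropan-1-ol | CC(C)(CO)c1cc(Br)c(O[Si](C(C)C)(C(C)C)C(C)C)cc1OCC=C(C)C
F7 | step 5 | 2-[5-bromo-2-(3-methylbut-2-enyloxy)-4-(triisopropylsilyloxy)phenyl]-2-methylpropanal | CC(C)(C=O)c1cc(Br)c(O[Si](C(C)C)(C(C)C)C(C)C)cc1OCC=C(C)C
F8 | step 15 | (2R)-3-[2,4-bis(tert-butyldimethylsilyloxy)phenyl]-2-[5-(2-methylbut-3-en-2-yl)-4-(3-methylbut-2-enyloxy)-2-(triisopropylsilyloxy)phenyl]propyl methanesulfonate | C=CC(C)(C)c1cc([C@@H](Cc2ccc(O[Si](C)(C)C(C)(C)C)cc2O[Si](C)(C)C(C)(C)C)COS(C)(=O)=O)c(O[Si](C(C)C)(C(C)C)C(C)C)cc1OCC=C(C)C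
A1 | alternative 1 | (E)-1-diazo-5,5-dimethyl-1-[(3R)-7-(triisopropylsilyloxy)chroman-3-yl]hepta-3,6-dien-2-one | C=CC(C)(C)/C=C/C(=O)C(=[N+]=[N-])[C@@H]1COc2cc(O[Si](C(C)C)(C(C)C)C(C)C)ccc2C1
A2 | alternative 1 | (triisopropylsilyloxy)ethyne | C#CO[Si](C(C)C)(C(C)C)C(C)C
A3 | alternative 1 | 2-(2-methylbut-3-en-2-yl)-5-(triisopropylsilyloxy)-4-[(3R)-7-(triisopropylsilyloxy)chroman-3-yl]phenol | C=CC(C)(C)c1cc([C@@H]2COc3cc(O[Si](C(C)C)(C(C)C)C(C)C)ccc3C2)c(O[Si](C(C)C)(C(C)C)C(C)C)cc1O
A4 | alternative 2 | (1E,8R)-9-(tert-butyldimethylsilyloxy)-1-methoxy-8-{5-(2-methylbut-3-en-2-yl)-4-(3-methylbut-2-enyloxy)-2-[2-(trimethylsilyl)ethoxymethoxy]phenyl}non-1-ene-3,5-dione | CO/C=C/C(=O)CC(=O)CC[C@@H](CO[Si](C)(C)C(C)(C)C)c1cc(C(C)(C)C=C)c(OCC=C(C)C)cc1OCOCC[Si](C)(C)C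
A5 | alternative 2 | 4-[(2R)-3-(tert-butyldimethylsilyloxy)-2-{5-(2-methylbut-3-en-2-yl)-4-(3-methylbut-2-enyloxy)-2-[2-(trimethylsilyl)ethoxymethoxy]phenyl}propyl]benzene-1,3-diol | Oc1ccc(C[C@@H](CO[Si](C)(C)C(C)(C)C)c2cc(C(C)(C)C=C)c(OCC=C(C)C)cc2OCOCC[Si](C)(C)C)c(O)c1
A6 | alternative 3 | pentafluorophenyl 2-[5-(2-methylbut-3-en-2-yl)-4-(3-methylbut-2-enyloxy)-2-(triisopropylsilyloxy)phenyl]acetate | C=CC(C)(C)c1cc(CC(=O)Oc2c(F)c(F)c(F)c(F)c2F)c(O[Si](C(C)C)(C(C)C)C(C)C)cc1OCC=C(C)C
A7 | alternative 3 | 2-[(phenylsulfonyl)methyl]-5-(triisopropylsilyloxy)phenol | O=S(=O)(Cc1ccc(O[Si](C(C)C)(C(C)C)C(C)C)cc1O)c1ccccc1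
A8 | alternative 3 | 6-methylene-3-(triisopropylsilyloxy)cyclohexa-2,4-dien-1-one | C=C1C=CC(O[Si](C(C)C)(C(C)C)C(C)C)=CC1=O
A9 | alternative 3 | (3R)-3-[5-(2-methylbut-3-en-2-yl)-4-(3-methylbut-2-enyloxy)-2-(triisopropylsilyloxy)phenyl]-7-(triisopropylsilyloxy)chroman-2-one | C=CC(C)(C)c1cc([C@H]2Cc3ccc(O[Si](C(C)C)(C(C)C)C(C)C)cc3OC2=O)c(O[Si](C(C)C)(C(C)C)C(C)C)cc1OCC=C(C)C
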